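**Retrosynthetic overview**
1. Target 28 ⇐ lactone 26 (dioxolane opened, C1–OH oxidised) ⇐ open-chain aldehyde 24: one CrCl2/NiCl2 operation joins C5 (iodoalkene) to C6 (aldehyde) to close the ten-membered ring, and the new C6 alkoxide then closes the lactone on the C12 ester.
2. 24 ⇐ aldehyde 15 + allyl bromide 19 (C7–C8, ligand-controlled chromium allylation, then the isovalerate); 15 ⇐ methyl ketone 6 + iodoallyl bromide 9 (C2–C3 enolate alkylation); 6 ⇐ (S)-lactic acid (C10).
3. Ring order: temporary cis-1,3-dioxolane across C1/C10 (step 10) → carbocycle C1–C10, then lactone ring O–C6–C7–C11–C12 (both in step 18) → dioxolane cleaved (step 19).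
4. Enabling feature: the cis C4=C5 bond keeps C5 on the side of C3, so the chain is already bent toward C6; the C11(=C13)–C12 acrylate on C7 lies 1,4 to the C6 oxygen; and the C1/C10 α-ketol can be held as a dioxolane ring with C1 sp3, which removes the five-membered closure of C5 onto C1 and turns the two arms toward each other.

Key step: step 18

Remark: C1–C15 are the germacrane positions of the target (ring C1–C10: C1 ketone, C4=C5, C6 lactone carbinol, C7 ring fusion, C8 ester carbinol, C10 tertiary carbinol; C11–C13 lactone carbons with C13 the exocyclic methylene; C14 methyl on C10; C15 methyl on C4).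
Remark: enolates and carbon–metal species are treated inside their step and are not numbered; compounds that could be isolated but are carried on in the same flask are numbered.
Assumption: in step 14 the (S,S)-ligand is written; if a model allylation shows the opposite facial sense, its (R,R)-antipode is used.

**Step 1**
Reactants: 1 (S)-lactic acid
Product: 2 (2S,5S)-2-tert-butyl-5-methyl-1,3-dioxolan-4-one
Conditions: pivalaldehyde, p-TsOH (cat.), pentane, reflux, Dean–Stark; crystallisation from pentane, −78 °C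
Reagents that add atoms: pivalaldehyde, CC(C)(C)C=O
Why: Acid-catalysed acetalisation under thermodynamic control (self-regeneration of stereocentres, first stage) should give the cis acetal, so the lactate centre sets the new acetal carbon (2S), which is enriched by crystallisation.

**Step 2**
Reactants: 2 (2S,5S)-2-tert-butyl-5-methyl-1,3-dioxolan-4-one
Product: 3 (2S,5R)-2-tert-butyl-5-methyl-5-(prop-2-en-1-yl)-1,3-dioxolan-4-one
Conditions: LiN(iPr)2, THF, −78 °C; allyl bromide, −78 → −30 °C
Reagents that add atoms: allyl bromide, C=CCBr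
Why: The lithium enolate is alkylated (SN2) on the face anti to the tert-butyl group, so the acetal centre hands the lactate configuration back to the new quaternary carbon (future C10, R).

**Step 3**
Reactants: 3 (2S,5R)-2-tert-butyl-5-methyl-5-(prop-2-en-1-yl)-1,3-dioxolan-4-one
Product: 4 (2R)-2-hydroxy-N-methoxy-N,2-dimethylpent-4-enamide
Conditions: MeNH(OMe)·HCl, iPrMgCl, THF, −20 → 0 °C; aq. NH4Cl
Reagents that add atoms: N,O-dimethylhydroxylamine hydrochloride, CNOC.Cl
Why: The chloromagnesium amide should open the activated acetal-ester (Weinreb amide formation) with loss of pivalaldehyde and without touching the quaternary centre.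

**Step 4**
Reactants: 4 (2R)-2-hydroxy-N-methoxy-N,2-dimethylpent-4-enamide
Product: 5 (2R)-N-methoxy-N,2-dimethyl-2-(triethylsilyloxy)pent-4-enamide
Conditions: Et3SiOTf, 2,6-lutidine, CH2Cl2, −78 → 0 °C
Reagents that add atoms: triethylsilyl trifluoromethanesulfonate, CC[Si](CC)(CC)OS(=O)(=O)C(F)(F)F
Why: Silyl triflate with 2,6-lutidine should silylate the hindered tertiary hydroxyl, and at the amide stage no α-hydrogen is present that could give an enol silyl ether.

**Step 5**
Reactants: 5 (2R)-N-methoxy-N,2-dimethyl-2-(triethylsilyloxy)pent-4-enamide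
Product: 6 (3R)-3-methyl-3-(triethylsilyloxy)hex-5-en-2-one
Conditions: MeMgBr, THF, 0 °C; aq. NH4Cl
Reagents that add atoms: methylmagnesium bromide, C[Mg]Br
Why: Weinreb ketone synthesis, in which the chelated tetrahedral magnesium intermediate should collapse only on work-up, so a single methyl group (future C2) is added.

**Step 6**
Reactants: 7 propargyl alcohol
Product: 8 (2Z)-3-iodo-2-methylprop-2-en-1-ol
Conditions: MeMgBr (2.5 equiv), CuI (10 mol %), THF, −10 °C → rt; then I2, −78 → 0 °C
Reagents that add atoms: methylmagnesium bromide, C[Mg]Br; iodine, [I][I]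
Why: Copper-catalysed anti-carbomagnesiation of the propargylic magnesium alkoxide should place methyl on the internal carbon and magnesium on the terminal carbon cis to the CH2O arm (five-membered chelate), and iodinolysis with retention should give the (Z)-iodoalkene that fixes the C4=C5 geometry of the target.

**Step 7**
Reactants: 8 (2Z)-3-iodo-2-methylprop-2-en-1-ol
Product: 9 (1Z)-3-bromo-1-iodo-2-methylprop-1-ene
Conditions: PBr3, Et2O, 0 °C
Reagents that add atoms: phosphorus tribromide, BrP(Br)Br
Why: SN2 substitution of the primary allylic alcohol through its phosphite ester should give the bromide without change of alkene geometry.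

**Step 8**
Reactants: 6 (3R)-3-methyl-3-(triethylsilyloxy)hex-5-en-2-one; 9 (1Z)-3-bromo-1-iodo-2-methylprop-1-ene
Product: 10 (1Z,6R)-1-iodo-2,6-dimethyl-6-(triethylsilyloxy)nona-1,8-dien-5-one
Conditions: LiN(iPr)2, THF, −78 °C; then 9, DMPU, −78 → −40 °C
Reagents that add atoms: none
Why: The ketone has α-hydrogens only on its methyl group, so kinetic deprotonation gives one lithium enolate, whose SN2 alkylation by the allylic bromide should form C2–C3 and leave the iodoalkene untouched.

**Step 9**
Reactants: 10 (1Z,6R)-1-iodo-2,6-dimethyl-6-(triethylsilyloxy)nona-1,8-dien-5-one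
Product: 11 (1Z,5S,6R)-1-iodo-2,6-dimethyl-6-(triethylsilyloxy)nona-1,8-dien-5-ol
Conditions: (R)-2-methyl-CBS-oxazaborolidine (0.2 equiv), catecholborane, toluene, −78 → −40 °C; MeOH, aq. NaHCO3
Reagents that add atoms: none
Why: Corey–Bakshi–Shibata reduction, in which the (R)-oxazaborolidine should tell the fully substituted C10 side from the methylene side and deliver hydride to the Re face of C1, giving the 1S carbinol, a temporary centre chosen so that the C2 and C9 arms become cis on the dioxolane, while catecholborane at low temperature leaves both alkenes alone.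

**Step 10**
Reactants: 11 (1Z,5S,6R)-1-iodo-2,6-dimethyl-6-(triethylsilyloxy)nona-1,8-dien-5-ol
Product: 13 (4R,5S)-5-[(3Z)-4-iodo-3-methylbut-3-en-1-yl]-2,2,4-trimethyl-4-(prop-2-en-1-yl)-1,3-dioxolane, via free 5,6-diol 12 (not isolated)
Conditions: CSA (cat.), MeOH, 0 °C → rt; then Me2C(OMe)2, acetone, CSA (cat.), rt
Reagents that add atoms: 2,2-dimethoxypropane, COC(C)(C)OC
Why: Acid methanolysis should remove the tertiary triethylsilyl ether and acetal exchange should then close the cis-1,3-dioxolane, the temporary ring that masks the C10 hydroxyl and keeps C1 at the alcohol level, with no stereocentre touched.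

**Step 11**
Reactants: 13 (4R,5S)-5-[(3Z)-4-iodo-3-methylbut-3-en-1-yl]-2,2,4-trimethyl-4-(prop-2-en-1-yl)-1,3-dioxolane
Product: 15 2-[(4R,5S)-5-[(3Z)-4-iodo-3-methylbut-3-en-1-yl]-2,2,4-trimethyl-1,3-dioxolan-4-yl]acetaldehyde, via terminal 1,2-diol 14 (not isolated)
Conditions: OsO4 (2 mol %), NaIO4 (4 equiv), 2,6-lutidine, dioxane/H2O 3:1, rt
Reagents that add atoms: osmium tetroxide, O=[Os](=O)(=O)=O; sodium periodate, [Na+].[O-]I(=O)(=O)=O
Why: Lemieux–Johnson oxidation, in which OsO4 should dihydroxylate the unhindered monosubstituted alkene far faster than the electron-poor trisubstituted iodoalkene and periodate should cleave the diol to the C8 aldehyde.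

**Step 12**
Reactants: 16 2-[(4-methoxyphenyl)methoxy]acetaldehyde; 17 methyl acrylate
Product: 18 methyl 3-hydroxy-4-[(4-methoxyphenyl)methoxy]-2-methylidenebutanoate (racemic)
Conditions: DABCO (1 equiv), dioxane/H2O 1:1, rt
Reagents that add atoms: none
Why: Morita–Baylis–Hillman reaction of an α-alkoxy aldehyde, whose carbinol centre is formed racemic and is erased in step 13.

**Step 13**
Reactants: 18 methyl 3-hydroxy-4-[(4-methoxyphenyl)methoxy]-2-methylidenebutanoate
Product: 19 methyl (2Z)-2-(bromomethyl)-4-[(4-methoxyphenyl)methoxy]but-2-enoate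
Conditions: NBS, Me2S, CH2Cl2, 0 °C → rt
Reagents that add atoms: N-bromosuccinimide, O=C1CCC(=O)N1Br
Why: The bromodimethylsulfonium salt formed from NBS and Me2S should activate the hydroxyl and bromide should enter in SN2′ fashion, giving the more stable (Z)-2-(bromomethyl)enoate in which the CH2OPMB group is cis to CH2Br.

**Step 14**
Reactants: 15 2-[(4R,5S)-5-[(3Z)-4-iodo-3-methylbut-3-en-1-yl]-2,2,4-trimethyl-1,3-dioxolan-4-yl]acetaldehyde; 19 methyl (2Z)-2-(bromomethyl)-4-[(4-methoxyphenyl)methoxy]but-2-enoate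
Product: 21 methyl (3S,4R)-4-hydroxy-5-[(4R,5S)-5-[(3Z)-4-iodo-3-methylbut-3-en-1-yl]-2,2,4-trimethyl-1,3-dioxolan-4-yl]-3-{[(4-methoxyphenyl)methoxy]methyl}-2-methylidenepentanoate, via trimethylsilyl ether 20 (not isolated)
Conditions: CrCl2 (10 mol %), (S,S)-1,8-bis(4-isopropyl-4,5-dihydrooxazol-2-yl)-3,6-diphenyl-9H-carbazole (12 mol %), Mn powder (2 equiv), Me3SiCl (1.5 equiv), iPr2NEt (0.3 equiv), THF, 0 °C → rt; then aq. citric acid
Reagents that add atoms: none
Why: Catalytic asymmetric Nozaki–Hiyama allylation (2-alkoxycarbonylallylation), in which the allyl species of trivalent chromium should attack through its γ-carbon in a Zimmerman–Traxler chair with the CH2OPMB group axial, setting C7 syn to the C8 oxygen, while the chiral bis(oxazolinyl)carbazole ligand on chromium, and not the remote C10 centre, should select the Si face of the aldehyde (8R), and without a nickel salt the iodoalkene is not touched.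

**Step 15**
Reactants: 21 methyl (3S,4R)-4-hydroxy-5-[(4R,5S)-5-[(3Z)-4-iodo-3-methylbut-3-en-1-yl]-2,2,4-trimethyl-1,3-dioxolan-4-yl]-3-{[(4-methoxyphenyl)methoxy]methyl}-2-methylidenepentanoate
Product: 22 methyl (3S,4R)-5-[(4R,5S)-5-[(3Z)-4-iodo-3-methylbut-3-en-1-yl]-2,2,4-trimethyl-1,3-dioxolan-4-yl]-3-{[(4-methoxyphenyl)methoxy]methyl}-4-[(3-methylbutanoyl)oxy]-2-methylidenepentanoate
Conditions: isovaleryl chloride, pyridine, DMAP (cat.), CH2Cl2, 0 °C → rt
Reagents that add atoms: 3-methylbutanoyl chloride, CC(C)CC(=O)Cl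
Why: DMAP-catalysed acylation of the secondary hydroxyl should install the isovalerate and at the same time block lactonisation of the C8 oxygen onto the C12 ester.

**Step 16**
Reactants: 22 methyl (3S,4R)-5-[(4R,5S)-5-[(3Z)-4-iodo-3-methylbut-3-en-1-yl]-2,2,4-trimethyl-1,3-dioxolan-4-yl]-3-{[(4-methoxyphenyl)methoxy]methyl}-4-[(3-methylbutanoyl)oxy]-2-methylidenepentanoate
Product: 23 methyl (3S,4R)-3-(hydroxymethyl)-5-[(4R,5S)-5-[(3Z)-4-iodo-3-methylbut-3-en-1-yl]-2,2,4-trimethyl-1,3-dioxolan-4-yl]-4-[(3-methylbutanoyl)oxy]-2-methylidenepentanoate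
Conditions: DDQ, CH2Cl2/pH 7 phosphate buffer 10:1, 0 °C; crude product taken on at once
Reagents that add atoms: none
Why: Oxidative cleavage of the 4-methoxybenzyl ether by DDQ (hydride abstraction, hydrolysis of the oxocarbenium ion) should free the C6 hydroxyl under buffered neutral conditions that spare the dioxolane, the acrylate and the iodoalkene and give the hydroxy ester no acid or base to lactonise with.

**Step 17**
Reactants: 23 methyl (3S,4R)-3-(hydroxymethyl)-5-[(4R,5S)-5-[(3Z)-4-iodo-3-methylbut-3-en-1-yl]-2,2,4-trimethyl-1,3-dioxolan-4-yl]-4-[(3-methylbutanoyl)oxy]-2-methylidenepentanoate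
Product: 24 methyl (3R,4R)-3-formyl-5-[(4R,5S)-5-[(3Z)-4-iodo-3-methylbut-3-en-1-yl]-2,2,4-trimethyl-1,3-dioxolan-4-yl]-4-[(3-methylbutanoyl)oxy]-2-methylidenepentanoate
Conditions: Dess–Martin periodinane, NaHCO3, CH2Cl2, 0 °C; filtration through buffered silica, used at once
Reagents that add atoms: none
Why: Dess–Martin oxidation under bicarbonate buffer should give the aldehyde without base, so that C7, which is α to the aldehyde and allylic to C11=C13, is neither epimerised nor drawn into conjugation.

**Step 18**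
Reactants: 24 methyl (3R,4R)-3-formyl-5-[(4R,5S)-5-[(3Z)-4-iodo-3-methylbut-3-en-1-yl]-2,2,4-trimethyl-1,3-dioxolan-4-yl]-4-[(3-methylbutanoyl)oxy]-2-methylidenepentanoate
Product: 26 (1S,6R,7R,8R,10R)-1,10-(isopropylidenedioxy)-8-(3-methylbutanoyloxy)germacra-4Z,11(13)-dien-6,12-olide, via macrocyclic hydroxy ester 25 (not isolated)
Conditions: CrCl2 (10 equiv), NiCl2 (2 mol %), DMSO/THF 3:1, 2 mM, 24 added by syringe pump over 12 h, rt then 40 °C; aq. sodium serinate; PPTS (cat.), CH2Cl2, rt
Reagents that add atoms: none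
Why: NiCl2 is reduced by CrCl2 to zerovalent nickel, which inserts into the C5–I bond; transmetalation gives the (Z)-alkenyl species of trivalent chromium with retained geometry, which adds to the C6 aldehyde, and the chromium alkoxide 25 then attacks the C12 methyl ester with loss of methanol. The closest known reaction type is the Nozaki–Hiyama–Kishi macrocyclisation of an iodoalkene onto an aldehyde to a medium carbocycle, joined here to the alkoxide lactonisation known from chromium-mediated α-methylene-γ-butyrolactone syntheses. The ten-membered ring closes by 10-exo-trig addition to C6=O and the lactone by 5-exo-trig acyl substitution, so one operation should deliver the C5–C6 bond and both rings of the target. The only new stereocentre, C6, is controlled by C7: the sp2 carbon C11 stands anti to the incoming C5 (Felkin–Anh), the tether forces C8 gauche to the forming bond, and the bulky chromium-bound oxygen takes the outside position anti to C7–C8, so C5 should add to the Re face and give 6R with H6 anti to H7, the arrangement that lactonises to the trans-fused ring. The step needs aldehyde-over-ketone and ring-over-chain selectivity: the first is secured because C1 is an sp3 carbon inside the cis-dioxolane (a free C1 ketone would be attacked 5-exo by C5), the second by that same ring, which holds the C2 and C9 arms on one side, by the cis C4=C5 bond and by slow addition at 2 mM. The esters, the acetal and the acrylate are inert to alkenylchromium reagents, and no base is present that could epimerise C7.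

**Step 19**
Reactants: 26 (1S,6R,7R,8R,10R)-1,10-(isopropylidenedioxy)-8-(3-methylbutanoyloxy)germacra-4Z,11(13)-dien-6,12-olide
Product: 27 (1S,6R,7R,8R,10R)-1,10-dihydroxy-8-(3-methylbutanoyloxy)germacra-4Z,11(13)-dien-6,12-olide
Conditions: AcOH/H2O/THF 3:1:1, 40 °C
Reagents that add atoms: none
Why: Mild acid hydrolysis should open the isopropylidene acetal, the temporary ring, while the lactone, the isovalerate and the allylic C6–O bond are stable to aqueous acetic acid.

**Step 20**
Reactants: 27 (1S,6R,7R,8R,10R)-1,10-dihydroxy-8-(3-methylbutanoyloxy)germacra-4Z,11(13)-dien-6,12-olide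
Product: 28 CNP0105188.1, (6R,7R,8R,10R)-10-hydroxy-8-(3-methylbutanoyloxy)-1-oxogermacra-4Z,11(13)-dien-6,12-olide
Conditions: Dess–Martin periodinane, NaHCO3, CH2Cl2, 0 °C → rt
Reagents that add atoms: none
Why: Dess–Martin oxidation can act only on the secondary C1 hydroxyl (C10 is tertiary), which removes the temporary C1 centre and should give the α-ketol of the target without base-induced ketol shift or epimerisation.

**Compound list**
1 | (S)-lactic acid | C[C@H](O)C(=O)O | starting material
2 | (2S,5S)-2-tert-butyl-5-methyl-1,3-dioxolan-4-one | C[C@@H]1O[C@H](C(C)(C)C)OC1=O | intermediate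
3 | (2S,5R)-2-tert-butyl-5-methyl-5-(prop-2-en-1-yl)-1,3-dioxolan-4-one | C=CC[C@@]1(C)O[C@H](C(C)(C)C)OC1=O | intermediate
4 | (2R)-2-hydroxy-N-methoxy-N,2-dimethylpent-4-enamide | C=CC[C@@](C)(O)C(=O)N(C)OC | intermediate
5 | (2R)-N-methoxy-N,2-dimethyl-2-(triethylsilyloxy)pent-4-enamide | C=CC[C@@](C)(O[Si](CC)(CC)CC)C(=O)N(C)OC | intermediate
6 | (3R)-3-methyl-3-(triethylsilyloxy)hex-5-en-2-one | C=CC[C@@](C)(O[Si](CC)(CC)CC)C(C)=O | intermediate
7 | propargyl alcohol | C#CCO | starting material
8 | (2Z)-3-iodo-2-methylprop-2-en-1-ol | OC/C(C)=C\I | intermediate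
9 | (1Z)-3-bromo-1-iodo-2-methylprop-1-ene | BrC/C(C)=C\I | intermediate
10 | (1Z,6R)-1-iodo-2,6-dimethyl-6-(triethylsilyloxy)nona-1,8-dien-5-one | C=CC[C@@](C)(O[Si](CC)(CC)CC)C(=O)CC/C(C)=C\I | intermediate
11 | (1Z,5S,6R)-1-iodo-2,6-dimethyl-6-(triethylsilyloxy)nona-1,8-dien-5-ol | C=CC[C@@](C)(O[Si](CC)(CC)CC)[C@@H](O)CC/C(C)=C\I | intermediate
12 | (1Z,5S,6R)-1-iodo-2,6-dimethylnona-1,8-diene-5,6-diol | C=CC[C@@](C)(O)[C@@H](O)CC/C(C)=C\I | intermediate
13 | (4R,5S)-5-[(3Z)-4-iodo-3-methylbut-3-en-1-yl]-2,2,4-trimethyl-4-(prop-2-en-1-yl)-1,3-dioxolane | C=CC[C@@]1(C)OC(C)(C)O[C@H]1CC/C(C)=C\I | intermediate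
14 | 3-[(4R,5S)-5-[(3Z)-4-iodo-3-methylbut-3-en-1-yl]-2,2,4-trimethyl-1,3-dioxolan-4-yl]propane-1,2-diol (both epimers at the secondary carbinol) | OCC(O)C[C@@]1(C)OC(C)(C)O[C@H]1CC/C(C)=C\I | intermediate
15 | 2-[(4R,5S)-5-[(3Z)-4-iodo-3-methylbut-3-en-1-yl]-2,2,4-trimethyl-1,3-dioxolan-4-yl]acetaldehyde | O=CC[C@@]1(C)OC(C)(C)O[C@H]1CC/C(C)=C\I | intermediate
16 | 2-[(4-methoxyphenyl)methoxy]acetaldehyde | COc1ccc(COCC=O)cc1 | starting material
17 | methyl acrylate | C=CC(=O)OC | starting material
18 | methyl 3-hydroxy-4-[(4-methoxyphenyl)methoxy]-2-methylidenebutanoate (racemic) | COC(=O)C(=C)C(O)COCc1ccc(OC)cc1 | intermediate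
19 | methyl (2Z)-2-(bromomethyl)-4-[(4-methoxyphenyl)methoxy]but-2-enoate | COC(=O)/C(CBr)=C/COCc1ccc(OC)cc1 | intermediate
20 | trimethylsilyl ether of 21 (O8–SiMe3) | COC(=O)C(=C)[C@@H](COCc1ccc(OC)cc1)[C@H](O[Si](C)(C)C)C[C@@]1(C)OC(C)(C)O[C@H]1CC/C(C)=C\I | intermediate
21 | methyl (3S,4R)-4-hydroxy-5-[(4R,5S)-5-[(3Z)-4-iodo-3-methylbut-3-en-1-yl]-2,2,4-trimethyl-1,3-dioxolan-4-yl]-3-{[(4-methoxyphenyl)methoxy]methyl}-2-methylidenepentanoate | COC(=O)C(=C)[C@@H](COCc1ccc(OC)cc1)[C@H](O)C[C@@]1(C)OC(C)(C)O[C@H]1CC/C(C)=C\I | intermediate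
22 | methyl (3S,4R)-5-[(4R,5S)-5-[(3Z)-4-iodo-3-methylbut-3-en-1-yl]-2,2,4-trimethyl-1,3-dioxolan-4-yl]-3-{[(4-methoxyphenyl)methoxy]methyl}-4-[(3-methylbutanoyl)oxy]-2-methylidenepentanoate | COC(=O)C(=C)[C@@H](COCc1ccc(OC)cc1)[C@H](OC(=O)CC(C)C)C[C@@]1(C)OC(C)(C)O[C@H]1CC/C(C)=C\I | intermediate
23 | methyl (3S,4R)-3-(hydroxymethyl)-5-[(4R,5S)-5-[(3Z)-4-iodo-3-methylbut-3-en-1-yl]-2,2,4-trimethyl-1,3-dioxolan-4-yl]-4-[(3-methylbutanoyl)oxy]-2-methylidenepentanoate | COC(=O)C(=C)[C@@H](CO)[C@H](OC(=O)CC(C)C)C[C@@]1(C)OC(C)(C)O[C@H]1CC/C(C)=C\I | intermediate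
24 | methyl (3R,4R)-3-formyl-5-[(4R,5S)-5-[(3Z)-4-iodo-3-methylbut-3-en-1-yl]-2,2,4-trimethyl-1,3-dioxolan-4-yl]-4-[(3-methylbutanoyl)oxy]-2-methylidenepentanoate | COC(=O)C(=C)[C@@H](C=O)[C@H](OC(=O)CC(C)C)C[C@@]1(C)OC(C)(C)O[C@H]1CC/C(C)=C\I | intermediate
25 | methyl (1S,6R,7S,8R,10R)-6-hydroxy-1,10-(isopropylidenedioxy)-8-(3-methylbutanoyloxy)germacra-4Z,11(13)-dien-12-oate (ten-membered ring closed, lactone open) | COC(=O)C(=C)[C@H]1[C@H](O)/C=C(/C)CC[C@@H]2OC(C)(C)O[C@]2(C)C[C@H]1OC(=O)CC(C)C | intermediate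
26 | (1S,6R,7R,8R,10R)-1,10-(isopropylidenedioxy)-8-(3-methylbutanoyloxy)germacra-4Z,11(13)-dien-6,12-olide | C=C1C(=O)O[C@@H]2/C=C(/C)CC[C@@H]3OC(C)(C)O[C@]3(C)C[C@@H](OC(=O)CC(C)C)[C@@H]12 | intermediate
27 | (1S,6R,7R,8R,10R)-1,10-dihydroxy-8-(3-methylbutanoyloxy)germacra-4Z,11(13)-dien-6,12-olide | C=C1C(=O)O[C@@H]2/C=C(/C)CC[C@H](O)[C@](C)(O)C[C@@H](OC(=O)CC(C)C)[C@@H]12 | intermediate
28 | CNP0105188.1, (6R,7R,8R,10R)-10-hydroxy-8-(3-methylbutanoyloxy)-1-oxogermacra-4Z,11(13)-dien-6,12-olide | C=C1C(=O)O[C@@H]2/C=C(/C)CCC(=O)[C@](C)(O)C[C@@H](OC(=O)CC(C)C)[C@@H]12 | target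

**Step count and risks**
Total: 20 steps. Longest linear sequence: 16 steps from (S)-lactic acid (steps 1–5, 8–11, 14–20). The two side branches are steps 6–7 and 12–13.

Steps most likely to fail:

1. Step 18. Two processes can go wrong: intermolecular coupling can outrun the ten-membered closure (held back by the dioxolane turn and slow addition at 2 mM), and C5 can add to the Si face of the aldehyde (poor facial selectivity at C6). The fallback answers the second by fixing C6 through a stereospecific inversion instead of substrate control. It sets out from 24: the CrCl2/NiCl2 closure is worked up at room temperature without acid or heating to isolate the (6S)-epimer of 25 F4. The methyl ester alone is cleaved with Me3SnOH (1,2-dichloroethane, 70 °C) to give the (6S)-hydroxy acid F5. Mitsunobu lactonisation (PPh3, DIAD, THF, 0 °C) then closes the lactone with inversion at C6 and returns to the route at 26.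

2. Step 14. The chiral chromium complex may fail to override the substrate (poor facial selectivity at C8), or the γ-alkoxy allylchromium species may lose its alkoxide by β-elimination. The fallback gives up catalyst control for a ligand-free Barbier reaction and a separation. It sets out from 15 and 19: indium powder in THF/H2O 1:1 at room temperature should give, through the same six-membered chair, only 7,8-syn adducts but with no control of the aldehyde face, that is 21 together with the (3R,4S)-diastereomer of 21 F3. Chromatography separates them and the route is rejoined at 21.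

3. Step 8. Proton exchange between the product ketone and unreacted enolate can lead to double alkylation, and some O-alkylation is possible. The fallback replaces the ketone enolate by an azaenolate. It sets out from 6: Me2NNH2 (EtOH, AcOH cat., 60 °C) gives the N,N-dimethylhydrazone of 6 F1; LiN(iPr)2 (THF, −78 → 0 °C) then 9 gives the alkylated hydrazone F2 by clean monoalkylation; CuCl2 in THF/pH 7 buffer hydrolyses F2 and returns to the route at 10.

**Further compounds**
F1 | step 8 | (E)-N,N-dimethylhydrazone of (3R)-3-methyl-3-(triethylsilyloxy)hex-5-en-2-one | C=CC[C@@](C)(O[Si](CC)(CC)CC)/C(C)=N/N(C)C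
F2 | step 8 | (E)-N,N-dimethylhydrazone of (1Z,6R)-1-iodo-2,6-dimethyl-6-(triethylsilyloxy)nona-1,8-dien-5-one | C=CC[C@@](C)(O[Si](CC)(CC)CC)/C(CC/C(C)=C\I)=N/N(C)C
F3 | step 14 | methyl (3R,4S)-4-hydroxy-5-[(4R,5S)-5-[(3Z)-4-iodo-3-methylbut-3-en-1-yl]-2,2,4-trimethyl-1,3-dioxolan-4-yl]-3-{[(4-methoxyphenyl)methoxy]methyl}-2-methylidenepentanoate | COC(=O)C(=C)[C@H](COCc1ccc(OC)cc1)[C@@H](O)C[C@@]1(C)OC(C)(C)O[C@H]1CC/C(C)=C\I
F4 | step 18 | methyl (1S,6S,7S,8R,10R)-6-hydroxy-1,10-(isopropylidenedioxy)-8-(3-methylbutanoyloxy)germacra-4Z,11(13)-dien-12-oate | COC(=O)C(=C)[C@H]1[C@@H](O)/C=C(/C)CC[C@@H]2OC(C)(C)O[C@]2(C)C[C@H]1OC(=O)CC(C)C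
F5 | step 18 | (1S,6S,7S,8R,10R)-6-hydroxy-1,10-(isopropylidenedioxy)-8-(3-methylbutanoyloxy)germacra-4Z,11(13)-dien-12-oic acid | OC(=O)C(=C)[C@H]1[C@@H](O)/C=C(/C)CC[C@@H]2OC(C)(C)O[C@]2(C)C[C@H]1OC(=O)CC(C)C
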